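The rate constants stand for no real mixture; what happens was integrated by code.

Follow every mole of G through the flasks below, and turn each constant into a time at the charge.

| setting | green | red | violet | amber |
|---|---|---|---|---|
| G | 0.20 M | 0.20 M | 0.20 M | 0.20 M |
| temperature | 0 °C | −20 °C |  | −40 °C |
| time | 20 h | 20 h | 20 h | 20 h |
| remark |  |  | at −40 °C until 6.0 h, from then on at 0 °C |  |

- the flask that comes out highest in share of E in all that became E or Q or Z, or "all alike" when all lie within 1.5 percentage points (green / red / violet / amber / all alike)
- share of E in all that became E or Q or Z, green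
- share of E in all that became E or Q or Z, red
- share of E in all that became E or Q or Z, violet
- share of E in all that became E or Q or Z, amber

- in percentages every species weighs as the G in it: one G2 counts as two
- for E the D are counted in
- for a step with 2 of a species take k times the square, and two of it per event
- as a solid, counted per litre of solution: D
- the constants hold at 0 °C; other temperatures follow from the activation energies and enthalpies

    E → Z (k1 = 0.0223 /h, Ea1 = 98.0 kJ/mol)
    E ⇌ Q (k2 = 0.401 /h, Ea2 = 87.0 kJ/mol)
    G ⇌ E (K3 = 2.48, k3 = 1.20 /h, Ea3 = 75.0 kJ/mol, ΔH3 = 24.0 kJ/mol)
    D ⇌ E, rate k4*(cs4 - [E]) while solid is left; crystals form when [E] > cs4 (cs4 = 0.14 M, k4 = 8.11 /h)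
    G ⇌ Q (K5 = 16.8, k5 = 0.0591 /h, Ea5 = 93.0 kJ/mol, ΔH5 = 23.0 kJ/mol)
    2 G → G2 (k6 = 0.323 /M/h, Ea6 = 75.0 kJ/mol)
    (constants at 0 °C)

G, the substrate, goes to E, to Q or, two at a time, to G2. E in turn goes to Q or Z, and above 0.14 M dissolved E drops out as crystals D, which stay booked under E. G still left and G2 stand outside the share, so the books asked for have three entries: E, Q and Z. At 0 °C the ledger opens with these half-lives, each for one step alone:

G to E, forward: 0.578 h
G to Q, forward: 11.7 h
G to G2, first half-life at the charge: 7.74 h
E to Q, forward: 1.73 h
E to Z: 31.1 h

G reaches E faster than it reaches Q directly, so E fills first. What E keeps then turns on its exchange with Q, which runs both ways. Let k be the rate constant of E to Q, 0.401 /h, and K the ratio Q/E at balance: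

K = 16.8 / 2.48 = 6.77
τ = ln(2) / (k(1 + 1/K)) = 1.51 h

This τ is the exchange half-life, the half-life of the gap between E and Q and their balance, both ways together. Hold it against the reading time.

In green, 20 h holds 13.2 exchange half-lives, so this reckoning puts the pair near balance: thermodynamic control. E then keeps its balance part of the pair, and Z leaks from E at 0.0223 /h:

E in the pair: 1/(1 + K) = 12.9%
leak from the pair: 0.0223 /h times that part = 0.00287 /h
green share: 12.9% less the leak over 20 h = 12.1%

Amber is colder. E to Z gains a factor 1600 between −40 °C and 0 °C. On a logarithmic scale each step's gain goes with its activation energy, so E to Q gains 715. K is taken as unchanged, since the two enthalpies differ by 1.00 kJ/mol. Then τ in amber is 1080 h: kinetic control. Q per E comes by two routes, E aged on average over the reading time divided by 2, and G going directly: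

through E: 0.00561
directly from G: 0.0126
amber share: 1/(1 + sum) = 98.2%

This reckoning puts amber above green and gives no figure for red or violet.

The forecast names amber, with green 11.7%, red 73.5%, violet 12.4% and amber 98%, on the ground that “the strongly activated drain from E to Q is almost frozen” in the cold.

The simulation gives amber highest: green 11.3%, red 71.7%, violet 11.9%, amber 98.0%. The reckoned 12.1% and 98.2% stand beside green's 11.3% and amber's 98.0%.

Green reads so low because E and Q exchange, though this is a part of the picture: with that step taken away, both ways, green stands at 42.2% against 11.3%, a shift of 31 percentage points. In amber the early hour of the reading is the largest single effect, not the main reason: read at 200 h, amber stands at 89.5% against 98.0%. The same τ serves violet. Its cold stretch to 6.0 h leaves E at 2.38% and Q at 0.0352%, but the remaining time at 0 °C holds 9.27 exchange half-lives, and violet ends with E at 10.6%, Q at 71.8% and a share of 11.9%.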